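**Retrosynthetic overview**
1. The last operations are hydrogenolysis of all benzyl ethers and two bromine caps, preceded by galloylation of the top and middle 3-OH groups.
2. Feature: in the middle unit, O1–C2 and the cis C3–O bond are the two C–O bonds of a cis C2–C3 epoxide. The ring-A phenol oxygen (on C8a) opens it at benzylic C2 with inversion and closes middle ring C (6-endo) as the last ring.
3. The epoxide comes from a Z-alkene and that from an alkyne. The middle C4–C4a bond comes from a propargylic Friedel–Crafts alkylation of ring A by the cation of a catechin-8-yl aryl-propynol made from (+)-catechin-8-carbaldehyde.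
4. Ring A is phloroglucinol that already carries the top unit: the flavan-4-yl cation of bromine-capped (−)-epicatechin gives the 4β→6 bond. Its para oxygen is then silylated (future O1), its ortho oxygens benzylated, and its two remaining ring carbons are equivalent.
5. Ring order: the C rings of the bottom and top units come from the chiral pool; middle ring C is formed in the key step.

Key step: step 17

Remark: (+)-catechin 1, (−)-epicatechin 11, phloroglucinol 15, 3,4-bis(benzyloxy)benzaldehyde 7 and 3,4,5-tris(benzyloxy)benzoyl chloride 24 are taken as purchased.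
Remark: in the open-chain intermediates 19–22 the atoms carry the flavan numbers they will have in the middle unit (O1, C2, C3, C4, C4a, C8a).
Remark: middle C4 is formed at a planar cation remote from all stereocentres (step 13) and is the one centre not under substrate or reagent control; the plan accepts a chromatographic separation of the two C4 epimers there.

**Step 1**
Reactants: 1 (+)-catechin
Product: 2 5,7,3',4'-tetra-O-benzyl-(+)-catechin
Conditions: BnBr (4.4 equiv), K2CO3, DMF, 0 °C → rt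
Reagents that add atoms: benzyl bromide BrCc1ccccc1
Why: Williamson etherification of the four phenoxides; the weak base leaves the secondary 3-OH alone and does not epimerise C2.

**Step 2**
Reactants: 2 5,7,3',4'-tetra-O-benzyl-(+)-catechin
Product: 3 3,5,7,3',4'-penta-O-benzyl-(+)-catechin
Conditions: NaH, BnBr, n-Bu4NI (cat.), DMF, 0 °C → rt
Reagents that add atoms: benzyl bromide BrCc1ccccc1
Why: Williamson O-benzylation of the secondary alkoxide marks the bottom 3-OH as one that stays free in the target; with all phenols capped the flavan stereocentres are not at risk.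

**Step 3**
Reactants: 3 3,5,7,3',4'-penta-O-benzyl-(+)-catechin
Product: 4 8-bromo-3,5,7,3',4'-penta-O-benzyl-(+)-catechin
Conditions: NBS (1.05 equiv), CH2Cl2, −78 °C → rt
Reagents that add atoms: N-bromosuccinimide O=C1CCC(=O)N1Br
Why: Electrophilic aromatic bromination goes to C8, the most nucleophilic carbon of a benzylated flavan A ring (ortho to the pyran oxygen), a well-established regioselectivity.

**Step 4**
Reactants: 4 8-bromo-3,5,7,3',4'-penta-O-benzyl-(+)-catechin
Product: 6 3,5,7,3',4'-penta-O-benzyl-(+)-catechin-8-carbaldehyde, via 8-lithio-penta-O-benzylcatechin 5 (not isolated)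
Conditions: n-BuLi (1.1 equiv), THF, −78 °C; DMF, −78 → 0 °C; H2O
Reagents that add atoms: N,N-dimethylformamide CN(C)C=O
Why: Bromine–lithium exchange followed by formylation of the aryllithium with DMF places the one-carbon handle (future middle C4) regiospecifically at C8.

**Step 5**
Reactants: 7 3,4-bis(benzyloxy)benzaldehyde
Product: 8 4-ethynyl-1,2-bis(benzyloxy)benzene
Conditions: dimethyl (1-diazo-2-oxopropyl)phosphonate, K2CO3, MeOH–THF, rt
Reagents that add atoms: dimethyl (1-diazo-2-oxopropyl)phosphonate COP(=O)(OC)C(=[N+]=[N-])C(C)=O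
Why: Seyferth–Gilbert homologation with the Ohira–Bestmann reagent turns the aryl aldehyde into the terminal alkyne (future C3, C2 and ring B of the middle unit) under mild base.

**Step 6**
Reactants: 8 4-ethynyl-1,2-bis(benzyloxy)benzene; 6 3,5,7,3',4'-penta-O-benzyl-(+)-catechin-8-carbaldehyde
Product: 10 1-(penta-O-benzylcatechin-8-yl)-3-[3,4-bis(benzyloxy)phenyl]prop-2-yn-1-ol (both carbinol epimers), via lithium [3,4-bis(benzyloxy)phenyl]acetylide 9 (not isolated)
Conditions: 8, n-BuLi, THF, −78 °C; then 6, −78 → 0 °C; H2O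
Reagents that add atoms: none
Why: 1,2-Addition of a lithium acetylide to the non-enolisable aldehyde; the carbinol centre is formed without control, which does not matter because it is ionised in step 13.

**Step 7**
Reactants: 11 (−)-epicatechin
Product: 12 5,7,3',4'-tetra-O-benzyl-(−)-epicatechin
Conditions: BnBr (4.4 equiv), K2CO3, DMF, 0 °C → rt
Reagents that add atoms: benzyl bromide BrCc1ccccc1
Why: Williamson etherification of the phenols only, as in step 1; the 2R,3R centres of the future top unit are untouched.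

**Step 8**
Reactants: 12 5,7,3',4'-tetra-O-benzyl-(−)-epicatechin
Product: 13 4β-(2-ethoxyethoxy)-5,7,3',4'-tetra-O-benzyl-(−)-epicatechin
Conditions: DDQ, 2-ethoxyethanol, CH2Cl2, rt
Reagents that add atoms: 2-ethoxyethanol CCOCCO
Why: DDQ benzylic oxidation (hydride abstraction at C4, assisted by the 5,7-dioxygenated A ring) and capture of the cation by the alcohol trans to the 3-OH give the 4β-ether, a standard C4 activation of flavan-3-ols.

**Step 9**
Reactants: 13 4β-(2-ethoxyethoxy)-5,7,3',4'-tetra-O-benzyl-(−)-epicatechin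
Product: 14 6,8-dibromo-4β-(2-ethoxyethoxy)-5,7,3',4'-tetra-O-benzyl-(−)-epicatechin
Conditions: NBS (2.2 equiv), CH2Cl2, 0 °C → rt, dark
Reagents that add atoms: N-bromosuccinimide O=C1CCC(=O)N1Br
Why: Electrophilic bromination of both free A-ring carbons caps C6 and C8, so that this ring cannot act as a nucleophile in steps 10 and 13 and its later C4–aryl bond is less prone to acid cleavage; both bromines leave in the final hydrogenolysis.

**Step 10**
Reactants: 14 6,8-dibromo-4β-(2-ethoxyethoxy)-5,7,3',4'-tetra-O-benzyl-(−)-epicatechin; 15 phloroglucinol (5 equiv)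
Product: 16 6,8-dibromo-5,7,3',4'-tetra-O-benzyl-4β-(2,4,6-trihydroxyphenyl)-(−)-epicatechin
Conditions: TMSOTf (0.2 equiv), CH2Cl2–Et2O, −40 °C → rt
Reagents that add atoms: none
Why: Acid-promoted Friedel–Crafts coupling of the flavan-4-yl cation with threefold-symmetric phloroglucinol (every ring carbon is the same, the excess suppresses double alkylation); the arene enters trans to the 3-hydroxyl of the 2,3-cis flavan, which sets top C4 as 4β (3,4-trans), the established outcome for epicatechin-type cations.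

**Step 11**
Reactants: 16 6,8-dibromo-5,7,3',4'-tetra-O-benzyl-4β-(2,4,6-trihydroxyphenyl)-(−)-epicatechin
Product: 17 6,8-dibromo-5,7,3',4'-tetra-O-benzyl-4β-[2,6-dihydroxy-4-(triisopropylsilyloxy)phenyl]-(−)-epicatechin
Conditions: TIPSCl (1.05 equiv), imidazole, DMF, −10 → 0 °C
Reagents that add atoms: triisopropylsilyl chloride CC(C)[Si](Cl)(C(C)C)C(C)C
Why: Sterically controlled silylation: the para hydroxyl is the only phenol not flanked by the flavanyl group, so the bulky silyl chloride should select it over the two ortho phenols and the hindered 3-OH; this oxygen is the future O1.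

**Step 12**
Reactants: 17 6,8-dibromo-5,7,3',4'-tetra-O-benzyl-4β-[2,6-dihydroxy-4-(triisopropylsilyloxy)phenyl]-(−)-epicatechin
Product: 18 6,8-dibromo-5,7,3',4'-tetra-O-benzyl-4β-[2,6-bis(benzyloxy)-4-(triisopropylsilyloxy)phenyl]-(−)-epicatechin
Conditions: BnBr (2.5 equiv), K2CO3, acetone, 50 °C
Reagents that add atoms: benzyl bromide BrCc1ccccc1
Why: Williamson benzylation of the two remaining phenols (the secondary 3-OH is not deprotonated by K2CO3, and the heterogeneous base in acetone spares the aryl silyl ether) gives a ring A whose two free carbons are equivalent.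

**Step 13**
Reactants: 18 6,8-dibromo-5,7,3',4'-tetra-O-benzyl-4β-[2,6-bis(benzyloxy)-4-(triisopropylsilyloxy)phenyl]-(−)-epicatechin (1.5 equiv); 10 1-(penta-O-benzylcatechin-8-yl)-3-[3,4-bis(benzyloxy)phenyl]prop-2-yn-1-ol
Product: 19 open middle unit as alkyne: ring A of 18 bonded at its carbon between OTIPS and OBn (future C4a) to C4H(penta-O-benzylcatechin-8-yl)–C≡C–[3,4-bis(benzyloxy)phenyl]; C4 epimer as in the SMILES
Conditions: BF3·OEt2 (0.3 equiv), 4 Å molecular sieves, CH2Cl2, −78 → −30 °C; chromatographic separation of the C4 epimers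
Reagents that add atoms: none
Why: SN1 propargylic Friedel–Crafts alkylation: the cation of 10 (stabilised by the catechin A ring and the aryl alkyne) is taken up at its propargylic carbon by one of the two equivalent free carbons of ring A of 18 (they interchange by rotation about the bond to the top unit), while the bromine caps and the silyl ether leave no other nucleophilic carbon or oxygen on 18 to compete or to add to the alkyne; the new C4 centre arises at a planar cation far from every stereocentre, so no useful induction is expected, both C4 epimers should form, and the epimer drawn is separated from its diastereomer by chromatography.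

**Step 14**
Reactants: 19 open middle unit as alkyne
Product: 20 open middle unit as (Z)-alkene (C3=C2 cis, C4 unchanged)
Conditions: H2 (1 atm), Pd/CaCO3 poisoned with Pb(OAc)2 (Lindlar catalyst), quinoline, EtOAc, rt
Reagents that add atoms: none
Why: Lindlar semihydrogenation adds hydrogen syn and stops at the Z-alkene; aryl bromides, benzyl ethers and the silyl ether are not touched on the poisoned catalyst.

**Step 15**
Reactants: 20 open middle unit as (Z)-alkene
Product: 21 open middle unit as (2S,3R)-cis-epoxide with ring-A OTIPS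
Conditions: dimethyldioxirane (acetone solution, 1.5 equiv), CH2Cl2, −40 → −10 °C
Reagents that add atoms: dimethyldioxirane CC1(C)OO1
Why: Epoxidation with dimethyldioxirane is a concerted, acid-free oxygen transfer that keeps the Z geometry (cis-epoxide) and spares the acid-labile product; with C4–H in the alkene plane (minimum allylic 1,3-strain) the two faces are flanked by ring A and by the catechin ring, and attack is expected anti to ring A, the bulkier aryl (silyl ether, buttressed 5-OBn, top unit), which sets C3 as R and C2 as S, whereas a free ring-A phenol would have drawn the oxidant to its own face and led to the 3,4-cis series.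

**Step 16**
Reactants: 21 open middle unit as (2S,3R)-cis-epoxide with ring-A OTIPS
Product: 22 open middle unit as (2S,3R)-cis-epoxide with free ring-A phenol (precursor of the key step)
Conditions: n-Bu4NF (1.1 equiv), AcOH (1.2 equiv), THF, −20 → 0 °C; cold NaHCO3 work-up, crude used at once
Reagents that add atoms: none
Why: Fluoride cleaves the aryl silyl ether selectively, and the acetic acid buffer protonates the phenoxide as it forms so that base-induced 5-exo opening of the epoxide is avoided; no stereocentre is touched.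

**Step 17**
Reactants: 22 open middle unit as (2S,3R)-cis-epoxide with free ring-A phenol
Product: 23 protected trimer diol with the 3-OH of the top and middle units free
Conditions: (+)-camphorsulfonic acid (10 mol%), CH2Cl2, −40 → 0 °C
Reagents that add atoms: none
Why: Camphorsulfonic acid activates the epoxide oxygen, the C2–O bond is loosened because the developing positive charge at C2 is benzylic and stabilised by the para-benzyloxy group of ring B, and the ring-A phenol oxygen (on C8a) attacks C2 from the side opposite to the leaving oxygen. The closest known reaction type is the acid-promoted endo opening of aryl-activated epoxides by an internal hydroxyl group, as used to close chroman-3-ols from epoxidised 1,3-diarylpropenes. Ring C of the middle unit (O1, C2, C3, C4, C4a, C8a) is closed in the 6-endo-tet mode; the competing 5-exo-tet attack at C3 would give a dihydrobenzofuran. The only new stereocentre is C2, set by inversion of the (2S)-epoxide carbon to 2R, so that the cis-epoxide delivers the 2,3-cis relationship, while C3 (R, the former epoxide oxygen, now the free 3-OH) and C4 are carried over unchanged as 3,4-trans. The step needs endo regioselectivity and clean inversion: the first is secured by the electron-rich ring B on C2 and by the crowded C3 next to the diarylmethine, the second by the tethered nucleophile, the catalytic weak acid, the low temperature and the non-ionising solvent, which favour a loose SN2 opening over a free benzylic cation. The bromine-capped top unit, the benzyl ethers and the free top 3-OH (too remote to reach the epoxide) are spectators.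

**Step 18**
Reactants: 23 protected trimer diol; 24 3,4,5-tris(benzyloxy)benzoyl chloride (3 equiv)
Product: 25 protected trimer 3,3-di-O-[3,4,5-tris(benzyloxy)benzoyl] ester (top and middle 3-O-gallates, benzyl-protected)
Conditions: 24, DMAP, Et3N, CH2Cl2, rt → 35 °C
Reagents that add atoms: none
Why: DMAP-catalysed acylation of the two free secondary 3-hydroxyls (the bottom 3-oxygen is a benzyl ether) with retention at C3, since only the O–H bonds react.

**Step 19**
Reactants: 25 protected trimer digallate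
Product: 26 CNP0112921.1
Conditions: H2 (1 atm), Pd(OH)2/C, NaOAc (2.5 equiv), THF–MeOH–H2O, rt
Reagents that add atoms: none
Why: Catalytic hydrogenolysis removes the nineteen benzyl ethers and the two aryl bromine caps in one operation, the acetate buffering the hydrogen bromide; the gallate esters, the interflavan bonds and all stereocentres are stable under these neutral conditions.

**Compound list**
1 | (+)-catechin | Oc1cc(O)c2c(c1)O[C@H](c1ccc(O)c(O)c1)[C@@H](O)C2 | starting material
2 | 5,7,3',4'-tetra-O-benzyl-(+)-catechin | c5c(OCc9ccccc9)cc(OCc9ccccc9)c6c5O[C@H](c8ccc(OCc9ccccc9)c(OCc9ccccc9)c8)[C@@H](O)C6 | intermediate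
3 | 3,5,7,3',4'-penta-O-benzyl-(+)-catechin | c5c(OCc9ccccc9)cc(OCc9ccccc9)c6c5O[C@H](c8ccc(OCc9ccccc9)c(OCc9ccccc9)c8)[C@@H](OCc9ccccc9)C6 | intermediate
4 | 8-bromo-3,5,7,3',4'-penta-O-benzyl-(+)-catechin | Brc5c(OCc9ccccc9)cc(OCc9ccccc9)c6c5O[C@H](c8ccc(OCc9ccccc9)c(OCc9ccccc9)c8)[C@@H](OCc9ccccc9)C6 | intermediate
5 | 8-lithio-penta-O-benzylcatechin (not isolated) | [Li]c5c(OCc9ccccc9)cc(OCc9ccccc9)c6c5O[C@H](c8ccc(OCc9ccccc9)c(OCc9ccccc9)c8)[C@@H](OCc9ccccc9)C6 | intermediate
6 | 3,5,7,3',4'-penta-O-benzyl-(+)-catechin-8-carbaldehyde | O=Cc5c(OCc9ccccc9)cc(OCc9ccccc9)c6c5O[C@H](c8ccc(OCc9ccccc9)c(OCc9ccccc9)c8)[C@@H](OCc9ccccc9)C6 | intermediate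
7 | 3,4-bis(benzyloxy)benzaldehyde | O=Cc8ccc(OCc9ccccc9)c(OCc9ccccc9)c8 | starting material
8 | 4-ethynyl-1,2-bis(benzyloxy)benzene | C#Cc8ccc(OCc9ccccc9)c(OCc9ccccc9)c8 | intermediate
9 | lithium [3,4-bis(benzyloxy)phenyl]acetylide (not isolated) | [Li]C#Cc8ccc(OCc9ccccc9)c(OCc9ccccc9)c8 | intermediate
10 | 1-(penta-O-benzylcatechin-8-yl)-3-[3,4-bis(benzyloxy)phenyl]prop-2-yn-1-ol, both carbinol epimers | OC(C#Cc8ccc(OCc9ccccc9)c(OCc9ccccc9)c8)c5c(OCc9ccccc9)cc(OCc9ccccc9)c6c5O[C@H](c8ccc(OCc9ccccc9)c(OCc9ccccc9)c8)[C@@H](OCc9ccccc9)C6 | intermediate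
11 | (−)-epicatechin | O[C@@H]1Cc2c(O)cc(O)cc2O[C@@H]1c8ccc(O)c(O)c8 | starting material
12 | 5,7,3',4'-tetra-O-benzyl-(−)-epicatechin | O[C@@H]1Cc2c(OCc9ccccc9)cc(OCc9ccccc9)cc2O[C@@H]1c8ccc(OCc9ccccc9)c(OCc9ccccc9)c8 | intermediate
13 | 4β-(2-ethoxyethoxy)-5,7,3',4'-tetra-O-benzyl-(−)-epicatechin | O[C@@H]1[C@@H](OCCOCC)c2c(OCc9ccccc9)cc(OCc9ccccc9)cc2O[C@@H]1c8ccc(OCc9ccccc9)c(OCc9ccccc9)c8 | intermediate
14 | 6,8-dibromo-4β-(2-ethoxyethoxy)-5,7,3',4'-tetra-O-benzyl-(−)-epicatechin | O[C@@H]1[C@@H](OCCOCC)c2c(OCc9ccccc9)c(Br)c(OCc9ccccc9)c(Br)c2O[C@@H]1c8ccc(OCc9ccccc9)c(OCc9ccccc9)c8 | intermediate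
15 | phloroglucinol | Oc1cc(O)cc(O)c1 | starting material
16 | 6,8-dibromo-5,7,3',4'-tetra-O-benzyl-4β-(2,4,6-trihydroxyphenyl)-(−)-epicatechin | O[C@@H]1[C@@H](c3c(O)cc(O)cc3O)c2c(OCc9ccccc9)c(Br)c(OCc9ccccc9)c(Br)c2O[C@@H]1c8ccc(OCc9ccccc9)c(OCc9ccccc9)c8 | intermediate
17 | 6,8-dibromo-5,7,3',4'-tetra-O-benzyl-4β-[2,6-dihydroxy-4-(triisopropylsilyloxy)phenyl]-(−)-epicatechin | O[C@@H]1[C@@H](c3c(O)cc(O[Si](C(C)C)(C(C)C)C(C)C)cc3O)c2c(OCc9ccccc9)c(Br)c(OCc9ccccc9)c(Br)c2O[C@@H]1c8ccc(OCc9ccccc9)c(OCc9ccccc9)c8 | intermediate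
18 | 6,8-dibromo-5,7,3',4'-tetra-O-benzyl-4β-[2,6-bis(benzyloxy)-4-(triisopropylsilyloxy)phenyl]-(−)-epicatechin | O[C@@H]1[C@@H](c3c(OCc9ccccc9)cc(O[Si](C(C)C)(C(C)C)C(C)C)cc3OCc9ccccc9)c2c(OCc9ccccc9)c(Br)c(OCc9ccccc9)c(Br)c2O[C@@H]1c8ccc(OCc9ccccc9)c(OCc9ccccc9)c8 | intermediate
19 | open middle unit as alkyne (ring A with OTIPS; C4 bears the catechin-8-yl group and the aryl alkyne) | O[C@@H]1[C@@H](c3c(OCc9ccccc9)cc(O[Si](C(C)C)(C(C)C)C(C)C)c(c3OCc9ccccc9)[C@H](c5c(OCc9ccccc9)cc(OCc9ccccc9)c6c5O[C@H](c8ccc(OCc9ccccc9)c(OCc9ccccc9)c8)[C@@H](OCc9ccccc9)C6)C#Cc8ccc(OCc9ccccc9)c(OCc9ccccc9)c8)c2c(OCc9ccccc9)c(Br)c(OCc9ccccc9)c(Br)c2O[C@@H]1c8ccc(OCc9ccccc9)c(OCc9ccccc9)c8 | intermediate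
20 | open middle unit as (Z)-alkene | O[C@@H]1[C@@H](c3c(OCc9ccccc9)cc(O[Si](C(C)C)(C(C)C)C(C)C)c(c3OCc9ccccc9)[C@H](c5c(OCc9ccccc9)cc(OCc9ccccc9)c6c5O[C@H](c8ccc(OCc9ccccc9)c(OCc9ccccc9)c8)[C@@H](OCc9ccccc9)C6)/C=C\c8ccc(OCc9ccccc9)c(OCc9ccccc9)c8)c2c(OCc9ccccc9)c(Br)c(OCc9ccccc9)c(Br)c2O[C@@H]1c8ccc(OCc9ccccc9)c(OCc9ccccc9)c8 | intermediate
21 | open middle unit as (2S,3R)-cis-epoxide, ring-A OTIPS | O[C@@H]1[C@@H](c3c(OCc9ccccc9)cc(O[Si](C(C)C)(C(C)C)C(C)C)c(c3OCc9ccccc9)[C@H](c5c(OCc9ccccc9)cc(OCc9ccccc9)c6c5O[C@H](c8ccc(OCc9ccccc9)c(OCc9ccccc9)c8)[C@@H](OCc9ccccc9)C6)[C@H]7O[C@H]7c8ccc(OCc9ccccc9)c(OCc9ccccc9)c8)c2c(OCc9ccccc9)c(Br)c(OCc9ccccc9)c(Br)c2O[C@@H]1c8ccc(OCc9ccccc9)c(OCc9ccccc9)c8 | intermediate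
22 | open middle unit as (2S,3R)-cis-epoxide, free ring-A phenol (key-step precursor) | O[C@@H]1[C@@H](c3c(OCc9ccccc9)cc(O)c(c3OCc9ccccc9)[C@H](c5c(OCc9ccccc9)cc(OCc9ccccc9)c6c5O[C@H](c8ccc(OCc9ccccc9)c(OCc9ccccc9)c8)[C@@H](OCc9ccccc9)C6)[C@H]7O[C@H]7c8ccc(OCc9ccccc9)c(OCc9ccccc9)c8)c2c(OCc9ccccc9)c(Br)c(OCc9ccccc9)c(Br)c2O[C@@H]1c8ccc(OCc9ccccc9)c(OCc9ccccc9)c8 | intermediate
23 | protected trimer diol (middle ring C closed, 2,3-cis-3,4-trans; top and middle 3-OH free) | O[C@@H]1[C@@H](c3c(OCc9ccccc9)cc4c(c3OCc9ccccc9)[C@H](c5c(OCc9ccccc9)cc(OCc9ccccc9)c6c5O[C@H](c8ccc(OCc9ccccc9)c(OCc9ccccc9)c8)[C@@H](OCc9ccccc9)C6)[C@@H](O)[C@@H](c8ccc(OCc9ccccc9)c(OCc9ccccc9)c8)O4)c2c(OCc9ccccc9)c(Br)c(OCc9ccccc9)c(Br)c2O[C@@H]1c8ccc(OCc9ccccc9)c(OCc9ccccc9)c8 | intermediate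
24 | 3,4,5-tris(benzyloxy)benzoyl chloride | ClC(=O)c7cc(OCc9ccccc9)c(OCc9ccccc9)c(OCc9ccccc9)c7 | starting material
25 | protected trimer digallate | O=C(O[C@@H]1[C@@H](c3c(OCc9ccccc9)cc4c(c3OCc9ccccc9)[C@H](c5c(OCc9ccccc9)cc(OCc9ccccc9)c6c5O[C@H](c8ccc(OCc9ccccc9)c(OCc9ccccc9)c8)[C@@H](OCc9ccccc9)C6)[C@@H](OC(=O)c7cc(OCc9ccccc9)c(OCc9ccccc9)c(OCc9ccccc9)c7)[C@@H](c8ccc(OCc9ccccc9)c(OCc9ccccc9)c8)O4)c2c(OCc9ccccc9)c(Br)c(OCc9ccccc9)c(Br)c2O[C@@H]1c8ccc(OCc9ccccc9)c(OCc9ccccc9)c8)c7cc(OCc9ccccc9)c(OCc9ccccc9)c(OCc9ccccc9)c7 | intermediate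
26 | CNP0112921.1 | O=C(O[C@@H]1[C@@H](c2c(O)cc3c(c2O)[C@H](c2c(O)cc(O)c4c2O[C@H](c2ccc(O)c(O)c2)[C@@H](O)C4)[C@@H](OC(=O)c2cc(O)c(O)c(O)c2)[C@@H](c2ccc(O)c(O)c2)O3)c2c(O)cc(O)cc2O[C@@H]1c1ccc(O)c(O)c1)c1cc(O)c(O)c(O)c1 | target

**Step count**
Total: 19 steps. Longest linear sequence: 13 steps (steps 7–12 from (−)-epicatechin, then steps 13–19).

**Steps most likely to fail**

1. Step 17 (key step). The epoxide may ionise fully at C2 before the phenol closes the ring, so that inversion is lost and the 2,3-trans isomer forms, or the phenol may attack C3 in the 5-exo mode. Fallback, from 20 back to 23: OsO4 (cat.) with N-methylmorpholine N-oxide dihydroxylates the Z-alkene syn on the face planned for step 15 and gives the erythro-diol F1. n-Bu4NF/AcOH frees the ring-A phenol to give the phenol diol F2. HC(OEt)3 with pyridinium p-toluenesulfonate gives the cyclic orthoformate F3. On warming in 1,2-dichloroethane F3 loses ethanol to the 1,3-dioxolan-2-ylium ion, and the phenol displaces the benzylic C2–O bond with inversion (orthoester cyclisation to a flavan-3-ol) to give the 3-O-formate F4. K2CO3 in MeOH removes the formyl group and the route is rejoined at 23.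

2. Step 15. Oxygen transfer may go to the alkene face syn to ring A (which would end in the 3,4-cis series), and the electron-rich aryl epoxide may open on isolation. Fallback, from 20 to 21, with the facial choice moved from the substrate to the reagent: Shi epoxidation with the glucose-derived oxazolidinone ketone for cis-alkenes, using the ketone enantiomer that converts cis-β-methylstyrene into (1S,2R)-1-phenylpropylene oxide, KHSO5 (as Oxone), K2CO3 buffer, MeCN–dimethoxymethane–water, 0 °C. The chiral dioxirane is also concerted, so the cis geometry is kept, and the basic medium protects the epoxide. This fallback makes no new compound (F0).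

3. Step 13. The crowded ring-A carbon (between OTIPS and a buttressed OBn) may react too slowly, so that the cation is diverted to its allenyl terminus or to C6 of another molecule of 10; in addition the lack of facial bias at C4 costs half of the material. Fallback, from 17 back to 19: the alkylation is run on the diphenol 17 with 10 (BF3·OEt2, CH2Cl2, −78 °C), where the reacting carbon is ortho to a free hydroxyl, more nucleophilic and unbuttressed, to give the diphenol alkyne F5. The two phenols are then benzylated (BnBr, K2CO3, acetone) to reach 19, with the same separation of C4 epimers. The low temperature is meant to keep the free ortho hydroxyl from adding to the alkyne.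

**Further compounds**
F1 | step 17 | erythro-2,3-diol of the open middle unit, ring-A OTIPS | O[C@@H]1[C@@H](c3c(OCc9ccccc9)cc(O[Si](C(C)C)(C(C)C)C(C)C)c(c3OCc9ccccc9)[C@H](c5c(OCc9ccccc9)cc(OCc9ccccc9)c6c5O[C@H](c8ccc(OCc9ccccc9)c(OCc9ccccc9)c8)[C@@H](OCc9ccccc9)C6)[C@@H](O)[C@@H](O)c8ccc(OCc9ccccc9)c(OCc9ccccc9)c8)c2c(OCc9ccccc9)c(Br)c(OCc9ccccc9)c(Br)c2O[C@@H]1c8ccc(OCc9ccccc9)c(OCc9ccccc9)c8
F2 | step 17 | erythro-2,3-diol of the open middle unit, free ring-A phenol | O[C@@H]1[C@@H](c3c(OCc9ccccc9)cc(O)c(c3OCc9ccccc9)[C@H](c5c(OCc9ccccc9)cc(OCc9ccccc9)c6c5O[C@H](c8ccc(OCc9ccccc9)c(OCc9ccccc9)c8)[C@@H](OCc9ccccc9)C6)[C@@H](O)[C@@H](O)c8ccc(OCc9ccccc9)c(OCc9ccccc9)c8)c2c(OCc9ccccc9)c(Br)c(OCc9ccccc9)c(Br)c2O[C@@H]1c8ccc(OCc9ccccc9)c(OCc9ccccc9)c8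
F3 | step 17 | cyclic 2,3-O-(ethoxymethylidene) orthoformate of F2 | O[C@@H]1[C@@H](c3c(OCc9ccccc9)cc(O)c(c3OCc9ccccc9)[C@H](c5c(OCc9ccccc9)cc(OCc9ccccc9)c6c5O[C@H](c8ccc(OCc9ccccc9)c(OCc9ccccc9)c8)[C@@H](OCc9ccccc9)C6)[C@H]7OC(OCC)O[C@H]7c8ccc(OCc9ccccc9)c(OCc9ccccc9)c8)c2c(OCc9ccccc9)c(Br)c(OCc9ccccc9)c(Br)c2O[C@@H]1c8ccc(OCc9ccccc9)c(OCc9ccccc9)c8
F4 | step 17 | middle 3-O-formate of 23 | O[C@@H]1[C@@H](c3c(OCc9ccccc9)cc4c(c3OCc9ccccc9)[C@H](c5c(OCc9ccccc9)cc(OCc9ccccc9)c6c5O[C@H](c8ccc(OCc9ccccc9)c(OCc9ccccc9)c8)[C@@H](OCc9ccccc9)C6)[C@@H](OC=O)[C@@H](c8ccc(OCc9ccccc9)c(OCc9ccccc9)c8)O4)c2c(OCc9ccccc9)c(Br)c(OCc9ccccc9)c(Br)c2O[C@@H]1c8ccc(OCc9ccccc9)c(OCc9ccccc9)c8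
F0 | step 15 | none | none
F5 | step 13 | diphenol alkyne (19 with the two ring-A benzyl ethers as free hydroxyls) | O[C@@H]1[C@@H](c3c(O)cc(O[Si](C(C)C)(C(C)C)C(C)C)c(c3O)[C@H](c5c(OCc9ccccc9)cc(OCc9ccccc9)c6c5O[C@H](c8ccc(OCc9ccccc9)c(OCc9ccccc9)c8)[C@@H](OCc9ccccc9)C6)C#Cc8ccc(OCc9ccccc9)c(OCc9ccccc9)c8)c2c(OCc9ccccc9)c(Br)c(OCc9ccccc9)c(Br)c2O[C@@H]1c8ccc(OCc9ccccc9)c(OCc9ccccc9)c8
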